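The oxolane is disconnected at C3–C4, O1–C2 and O1–C5, which leaves two propenylphenols and one molecule of water. The feature exploited is that ring A–C2–C3(CH3) and ring B–C5–C4(CH3) are two phenylpropanoid units joined only through their side-chain β-carbons, with O1 bridging the two benzylic carbons. A single laccase oxidation, steered by a dirigent protein, should couple (E)-isoeugenol 1 with (E)-4-propenylsyringol 2, forming these three bonds, the ring and all four stereocentres. Both precursors need a free para-hydroxyl, so the ring A methyl ether is installed afterwards, by a steric tag-and-cap relay that uses only routine protecting-group chemistry.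

Key step: step 1

Remark on locants: O1, C2 (bears ring A, the guaiacyl and later veratryl ring), C3, C4, C5 (bears ring B, the syringyl ring). With these locants the target is (2S,3S,4R,5R), that is 2,3-trans, 3,4-cis, 4,5-trans. It is the same compound as 4-[(2R,3R,4S,5S)-5-(3,4-dimethoxyphenyl)-3,4-dimethyloxolan-2-yl]-2,6-dimethoxyphenol, whose name counts the ring from the other side.

Assumption: both propenylphenols are bought as the pure E isomers. The laccase and the dirigent protein variant come from heterologous expression and count as catalysts, not as synthetic steps.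

Step 1
Reactants: 1 (E)-isoeugenol; 2 (E)-4-propenylsyringol
Product: 5 (2S,3S,4R,5R)-2-(4-hydroxy-3-methoxyphenyl)-5-(4-hydroxy-3,5-dimethoxyphenyl)-3,4-dimethyloxolane, via bis-quinone methide 3 (not isolated), via hydroxy quinone methide 4 (not isolated)
Conditions: laccase (Trametes versicolor, cat.), engineered dirigent protein (cat.), O2 (air), NaOAc buffer pH 5.0/acetone 9:1, 25 °C, slow co-feed of 1 (1.5 equiv) and 2; EtOAc extraction; then CF3CO2H (5 mol %), CH2Cl2, rt
Reagents that add atoms: water, O
Why: Proposed new method: the laccase takes one electron and one proton from each free para-hydroxyl, the two phenoxyl radicals, which carry spin density at the side-chain β-carbon, combine there to give the C3–C4 bond and bis-quinone methide 3, water adds to the more electrophilic guaiacyl methide carbon (O1–C2, giving 4) and the new benzylic hydroxyl adds to the syringyl methide carbon (O1–C5). The closest known reaction types are the laccase- or peroxidase-mediated dehydrodimerisation of propenylphenols, which is racemic and regiochemically mixed, and the dirigent-protein-controlled β–β homocoupling of coniferyl alcohol, whereas an enantioselective heterocoupling has not been demonstrated. The only ring formed, the oxolane, closes by a 5-exo-trig oxa-Michael addition in which the exocyclic C=C bond of the syringyl quinone methide is the acceptor. C3 (S) and C4 (R) are set irreversibly in the radical combination by the protein, which has to present the Re face of the β-carbon of the radical from 1 to the Si face of the β-carbon of the radical from 2 (unlike pairing, hence cis methyl groups, and one of the two mirror-image unlike pairings, hence the absolute sense). C2 (S) and C5 (R) are set by the substrate, since each aryl group prefers to lie trans to the neighbouring methyl group and the acid finish lets both benzylic C–O bonds reopen through para-hydroxybenzyl cations until this most stable trans,cis,trans isomer is reached without touching C3 or C4. The step needs β–β regioselectivity, cross- over homocoupling and facial control: the two ortho-methoxy groups of 2 shut off its ring-carbon coupling sites and give an engineered two-lobe pocket a handle for telling the partners apart, while slow co-feeding with the less easily oxidised 1 in excess keeps both radicals available and unbound radicals scarce.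

Step 2
Reactants: 5 diphenol oxolane
Product: 7 (2S,3S,4R,5R)-5-(4-acetoxy-3,5-dimethoxyphenyl)-2-[4-(tert-butyldiphenylsilyloxy)-3-methoxyphenyl]-3,4-dimethyloxolane, via ring A silyl ether 6 (not isolated)
Conditions: TBDPSCl (1.05 equiv), imidazole, DMF, 0 °C; then Ac2O, DMAP (cat.), 0 °C → rt
Reagents that add atoms: tert-butyl(chloro)diphenylsilane, CC(C)(C)[Si](Cl)(c1ccccc1)c1ccccc1; acetic anhydride, CC(=O)OC(C)=O
Why: Imidazole-promoted silylation of a phenol by a bulky chlorosilane is governed by access to silicon, so the ring A hydroxyl (one ortho-methoxy group) should react well ahead of the ring B hydroxyl (two ortho-methoxy groups), a difference that a small methyl electrophile could not be trusted to read, and DMAP-catalysed acetylation then caps the remaining ring B hydroxyl without touching any stereocentre.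

Step 3
Reactants: 7 ring A silyl ether, ring B acetate
Product: 8 (2S,3S,4R,5R)-5-(4-acetoxy-3,5-dimethoxyphenyl)-2-(4-hydroxy-3-methoxyphenyl)-3,4-dimethyloxolane
Conditions: Bu4NF, AcOH (1:1), THF, 0 °C
Reagents that add atoms: none
Why: Fluoride-mediated cleavage of an aryl silyl ether is driven by the strong Si–F bond and is fast at 0 °C, and the acetic acid buffer protonates the ring A phenoxide as it forms, so the ring B acetate should be neither cleaved nor transferred.

Step 4
Reactants: 8 ring A phenol, ring B acetate
Product: 9 (2S,3S,4R,5R)-5-(4-acetoxy-3,5-dimethoxyphenyl)-2-(3,4-dimethoxyphenyl)-3,4-dimethyloxolane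
Conditions: MeOH, PPh3, DIAD, THF, 0 °C → rt
Reagents that add atoms: methanol, CO
Why: Mitsunobu etherification: the only free phenol protonates the PPh3–DIAD betaine and its phenoxide displaces Ph3P=O from the methoxyphosphonium ion by SN2 attack at methyl, under neutral conditions that spare the acetate, the benzylic ethers and all four stereocentres.

Step 5
Reactants: 9 ring A dimethyl ether, ring B acetate
Product: 10 (2S,3S,4R,5R)-2-(3,4-dimethoxyphenyl)-5-(4-hydroxy-3,5-dimethoxyphenyl)-3,4-dimethyloxolane (target)
Conditions: NH3 (7 M in MeOH), 0 °C → rt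
Reagents that add atoms: none
Why: Aminolysis of an activated aryl ester (addition–elimination at the acetyl carbonyl) runs at room temperature in a weakly basic medium, well short of what would be needed to reopen the para-hydroxybenzyl ether at C5, so the configuration set in step 1 is kept.

Compound list
1 | (E)-isoeugenol, 2-methoxy-4-[(E)-prop-1-enyl]phenol | C/C=C/c1ccc(O)c(OC)c1 | starting material
2 | (E)-4-propenylsyringol, 2,6-dimethoxy-4-[(E)-prop-1-enyl]phenol | C/C=C/c1cc(OC)c(O)c(OC)c1 | starting material
3 | β–β-coupled bis(para-quinone methide): guaiacyl and syringyl quinone methides joined through the two methyl-bearing carbons, which already have the spatial arrangement of C3 and C4 of 5 (methide C=C geometry on the guaiacyl side not defined) | O=C1C(OC)=CC(=C[C@H](C)[C@@H](C=C2C=CC(=O)C(OC)=C2)C)C=C1OC | intermediate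
4 | benzylic alcohol from addition of water to the guaiacyl methide carbon of 3 (future C2, drawn with the configuration it has in 5), syringyl quinone methide intact | O=C1C(OC)=CC(=C[C@H](C)[C@@H]([C@H](O)c2ccc(O)c(OC)c2)C)C=C1OC | intermediate
5 | (2S,3S,4R,5R)-2-(4-hydroxy-3-methoxyphenyl)-5-(4-hydroxy-3,5-dimethoxyphenyl)-3,4-dimethyloxolane | COc1cc([C@H]2O[C@@H](c3cc(OC)c(O)c(OC)c3)[C@H](C)[C@@H]2C)ccc1O | intermediate
6 | (2S,3S,4R,5R)-2-[4-(tert-butyldiphenylsilyloxy)-3-methoxyphenyl]-5-(4-hydroxy-3,5-dimethoxyphenyl)-3,4-dimethyloxolane | COc1cc([C@H]2O[C@@H](c3cc(OC)c(O)c(OC)c3)[C@H](C)[C@@H]2C)ccc1O[Si](c4ccccc4)(c5ccccc5)C(C)(C)C | intermediate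
7 | (2S,3S,4R,5R)-5-(4-acetoxy-3,5-dimethoxyphenyl)-2-[4-(tert-butyldiphenylsilyloxy)-3-methoxyphenyl]-3,4-dimethyloxolane | COc1cc([C@H]2O[C@@H](c3cc(OC)c(OC(C)=O)c(OC)c3)[C@H](C)[C@@H]2C)ccc1O[Si](c4ccccc4)(c5ccccc5)C(C)(C)C | intermediate
8 | (2S,3S,4R,5R)-5-(4-acetoxy-3,5-dimethoxyphenyl)-2-(4-hydroxy-3-methoxyphenyl)-3,4-dimethyloxolane | COc1cc([C@H]2O[C@@H](c3cc(OC)c(OC(C)=O)c(OC)c3)[C@H](C)[C@@H]2C)ccc1O | intermediate
9 | (2S,3S,4R,5R)-5-(4-acetoxy-3,5-dimethoxyphenyl)-2-(3,4-dimethoxyphenyl)-3,4-dimethyloxolane | COc1ccc([C@H]2O[C@@H](c3cc(OC)c(OC(C)=O)c(OC)c3)[C@H](C)[C@@H]2C)cc1OC | intermediate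
10 | (2S,3S,4R,5R)-2-(3,4-dimethoxyphenyl)-5-(4-hydroxy-3,5-dimethoxyphenyl)-3,4-dimethyloxolane | COc1ccc([C@H]2O[C@@H](c3cc(OC)c(O)c(OC)c3)[C@H](C)[C@@H]2C)cc1OC | target

Total steps: 5. Longest linear sequence: 5 steps (from 1 or 2 to 10).

Steps most likely to fail

1. Step 1.
- Risk: unbound radicals may couple faster than protein-bound ones, giving homocoupling and β–ring-carbon or β–oxygen coupling of the radical from 1. The pocket may pair like faces or give poor facial control. The laccase may also go on to oxidise the product phenols.
- Fallback: known polar chemistry, setting out from 2 and coming back at 10, so that steps 2–5 are bypassed as well. Compound 2 is benzylated (BnBr, K2CO3, DMF) to benzyl ether F1, converted with NBS in aqueous acetone into bromohydrin F2 and oxidised with Dess–Martin periodinane to α-bromo ketone F3. The lithium enolate of purchased 1-(3,4-dimethoxyphenyl)propan-1-one (LiN(SiMe3)2, THF, −78 °C) is alkylated with F3 to give 1,4-diketone F4, which makes the same C3–C4 bond by enolate SN2. Paal–Knorr cyclodehydration (TsOH, toluene, reflux) gives furan F5. Monitored cis-hydrogenation over palladium on carbon, with loss of the benzyl group, gives racemic all-cis oxolane F6. Catalytic CF3CO2H in CH2Cl2 epimerises both benzylic centres to racemic trans,cis,trans oxolane F7. Preparative HPLC on a cellulose tris(3,5-dimethylphenylcarbamate) phase then delivers 10.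

2. Step 2.
- Risk: the silyl chloride may not discriminate fully between the two hydroxyls (double silylation or silylation at ring B), which would carry the wrong substitution pattern forward.
- Fallback: selective deprotection in place of selective protection, setting out from 5 and coming back at 8. Compound 5 is acetylated exhaustively (Ac2O, pyridine, DMAP) to diacetate F8. The less hindered ring A acetate is then removed by alcoholysis with immobilised Candida antarctica lipase B and n-butanol in MTBE.

3. Step 3.
- Risk: the acetyl group may be lost or transferred between molecules while fluoride sets the ring A phenoxide free.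
- Fallback: protecting groups are dropped altogether, setting out from 5 and coming back at 10. Compound 5 is treated with a deficit of PPh3 and DIAD and with MeOH in THF at 0 °C. This relies only on the modest kinetic preference for the less hindered ring A hydroxyl. Other methylation products are removed by chromatography and unreacted 5 is recycled.

Further compounds
F1 | step 1 | 2-(benzyloxy)-1,3-dimethoxy-5-[(E)-prop-1-enyl]benzene | C/C=C/c1cc(OC)c(OCc2ccccc2)c(OC)c1
F2 | step 1 | 1-[4-(benzyloxy)-3,5-dimethoxyphenyl]-2-bromopropan-1-ol (racemic, configuration of no consequence) | CC(Br)C(O)c1cc(OC)c(OCc2ccccc2)c(OC)c1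
F3 | step 1 | 1-[4-(benzyloxy)-3,5-dimethoxyphenyl]-2-bromopropan-1-one (racemic) | CC(Br)C(=O)c1cc(OC)c(OCc2ccccc2)c(OC)c1
F4 | step 1 | 1-[4-(benzyloxy)-3,5-dimethoxyphenyl]-4-(3,4-dimethoxyphenyl)-2,3-dimethylbutane-1,4-dione (mixture of diastereomers, both lost in the next step) | COc1ccc(C(=O)C(C)C(C)C(=O)c2cc(OC)c(OCc3ccccc3)c(OC)c2)cc1OC
F5 | step 1 | 2-[4-(benzyloxy)-3,5-dimethoxyphenyl]-5-(3,4-dimethoxyphenyl)-3,4-dimethylfuran | COc1ccc(-c2oc(-c3cc(OC)c(OCc4ccccc4)c(OC)c3)c(C)c2C)cc1OC
F6 | step 1 | rac-(2R,3S,4R,5S)-2-(3,4-dimethoxyphenyl)-5-(4-hydroxy-3,5-dimethoxyphenyl)-3,4-dimethyloxolane (all-cis, both enantiomers written) | COc1ccc([C@@H]2O[C@H](c3cc(OC)c(O)c(OC)c3)[C@H](C)[C@@H]2C)cc1OC.COc1ccc([C@H]2O[C@@H](c3cc(OC)c(O)c(OC)c3)[C@@H](C)[C@H]2C)cc1OC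
F7 | step 1 | rac-(2S,3S,4R,5R)-2-(3,4-dimethoxyphenyl)-5-(4-hydroxy-3,5-dimethoxyphenyl)-3,4-dimethyloxolane (racemate of 10, both enantiomers written) | COc1ccc([C@H]2O[C@@H](c3cc(OC)c(O)c(OC)c3)[C@H](C)[C@@H]2C)cc1OC.COc1ccc([C@@H]2O[C@H](c3cc(OC)c(O)c(OC)c3)[C@@H](C)[C@H]2C)cc1OC
F8 | step 2 | (2S,3S,4R,5R)-2-(4-acetoxy-3-methoxyphenyl)-5-(4-acetoxy-3,5-dimethoxyphenyl)-3,4-dimethyloxolane | COc1cc([C@H]2O[C@@H](c3cc(OC)c(OC(C)=O)c(OC)c3)[C@H](C)[C@@H]2C)ccc1OC(C)=O
F0 | step 3 | none | none
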